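Numbering: ring C1 (acyloxy CH), C2 (C=O), C3 (methyl, oxirane C), C4 (oxirane CH), C5 (CH2), C6 (CH); chain C7 (oxirane C), C14 (oxirane CH2), C8 (C=O), C9=C10, C11 (carbinol).
Retrosynthetic cuts, in order: the C1 ester and the C2/C8 carbonyls (back to alcohols); C8–C9 (vinyllithium plus epoxy aldehyde); both oxiranes (back to C3=C4 and C7=C14); C7–C8 and C7–C14 (hydroxymethyl and methyl added to a C7 carboxyl); last the ring bond C5–C6.
Enabling feature: with C7 as a carboxyl, C7–C6–C5–C4=C3 is a γ,δ-unsaturated acid, and C7, C6, C1, C2, C3 are the five carbons of 2-deoxy-D-ribono-1,5-lactone; the pyranone ring (O, C7, C6, C1, C2, C3) with a vinyl group (C4=C5) on C3 can therefore be exchanged for the carbocycle C1–C6 by a [3,3] shift.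
Forward: 2-deoxy-D-ribose → 6-methyl-6-vinyl δ-lactone 11 → Ireland–Claisen ring exchange to acid 14 (the carbocycle arises here) → C14 and C8 attached at C7 → side-chain oxirane, then ring oxirane → C9–C11 tail → ketal removal, C1 acylation, C2 oxidation.
Stereochemistry: C1 from the sugar; C3 of 11 by chelate-controlled vinyl addition; C6 by suprafacial transfer in the [3,3] step; C3/C4 oxirane anti to the cis ketal (cis to C7); C7 by Sharpless epoxidation under reagent control.

Key step: step 8

Remark: the locants above are used in the names of 12–31. Compounds 2 (anomers), 7 (carbinol) and 26 (C8) are carried as epimer mixtures because those centres are destroyed later. Organolithium and Grignard steps are balanced for a plain water quench.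

Step 1
Reactants: 1 2-deoxy-D-ribose
Product: 2 2-deoxy-3,4-O-isopropylidene-D-erythro-pentopyranose (anomer mixture)
Conditions: 2-methoxypropene, pyridinium p-toluenesulfonate (cat.), DMF, 0 °C
Reagents that add atoms: 2-methoxypropene, COC(C)=C
Why: Acid-catalysed ketalisation with an enol ether takes the only cis-vicinal diol of the pyranose form (O3/O4) and leaves the anomeric hydroxyl free, a standard protection of this sugar that creates no new fixed stereocentre.

Step 2
Reactants: 2 2-deoxy-3,4-O-isopropylidene-D-erythro-pentopyranose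
Product: 3 (4S,5R)-4,5-(isopropylidenedioxy)tetrahydro-2H-pyran-2-one
Conditions: PhI(OAc)2, TEMPO (2,2,6,6-tetramethylpiperidin-1-oxyl, cat.), CH2Cl2, rt
Reagents that add atoms: none
Why: Oxoammonium-mediated oxidation of a lactol to its lactone is routine and leaves the ketal and both stereocentres untouched.

Step 3
Reactants: 3 (4S,5R)-4,5-(isopropylidenedioxy)tetrahydro-2H-pyran-2-one
Product: 4 methyl 2-[(4S,5R)-5-(hydroxymethyl)-2,2-dimethyl-1,3-dioxolan-4-yl]acetate
Conditions: K2CO3 (0.1 equiv), MeOH, 0 °C; AcOH (0.2 equiv), concentrate cold, use at once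
Reagents that add atoms: methanol, CO
Why: Base-catalysed methanolysis (transesterification) of the δ-lactone in methanol as solvent frees the primary alcohol, the carbonate at 0 °C being too weak to start β-elimination of the ketal oxygen, and immediate use forestalls relactonisation.

Step 4
Reactants: 4 methyl 2-[(4S,5R)-5-(hydroxymethyl)-2,2-dimethyl-1,3-dioxolan-4-yl]acetate
Product: 5 methyl 2-[(4S,5S)-5-formyl-2,2-dimethyl-1,3-dioxolan-4-yl]acetate
Conditions: Dess–Martin periodinane, CH2Cl2, 0 °C to rt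
Reagents that add atoms: none
Why: Dess–Martin oxidation gives the α-alkoxy aldehyde without base, so the cis-dioxolane centre next to the formyl group should not epimerise.

Step 5
Reactants: 5 methyl 2-[(4S,5S)-5-formyl-2,2-dimethyl-1,3-dioxolan-4-yl]acetate; 6 methylmagnesium bromide
Product: 7 methyl 2-[(4S,5R)-5-(1-hydroxyethyl)-2,2-dimethyl-1,3-dioxolan-4-yl]acetate (carbinol epimers)
Conditions: 6 (1.1 equiv), THF, –78 °C; AcOH (1.2 equiv) at –78 °C
Reagents that add atoms: none
Why: Grignard addition to the aldehyde is far faster than to the methyl ester at –78 °C, the cold acid quench stops the alkoxide from closing onto the ester, and the new carbinol centre is irrelevant because it is oxidised in the next step.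

Step 6
Reactants: 7 methyl 2-[(4S,5R)-5-(1-hydroxyethyl)-2,2-dimethyl-1,3-dioxolan-4-yl]acetate
Product: 8 methyl 2-[(4S,5S)-5-acetyl-2,2-dimethyl-1,3-dioxolan-4-yl]acetate
Conditions: Dess–Martin periodinane, CH2Cl2, rt
Reagents that add atoms: none
Why: Dess–Martin oxidation of the secondary alcohol gives the α-alkoxy methyl ketone under neutral conditions and erases the unneeded carbinol centre.

Step 7
Reactants: 8 methyl 2-[(4S,5S)-5-acetyl-2,2-dimethyl-1,3-dioxolan-4-yl]acetate; 9 vinylmagnesium bromide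
Product: 11 (4S,5S,6S)-4,5-(isopropylidenedioxy)-6-methyl-6-vinyltetrahydro-2H-pyran-2-one, via bromomagnesium alkoxide 10 (not isolated)
Conditions: MgBr2·OEt2, CH2Cl2, –78 °C; 9 (1.2 equiv), –78 °C, then rt; H2O
Reagents that add atoms: none
Why: Cram-chelate Grignard addition in which magnesium bridges the ketone oxygen and the adjacent dioxolane oxygen, vinyl attacks the chelate face that bears only H (anti to the rest of the dioxolane) and so sets C3 with vinyl cis to the ketal oxygens, and the tertiary alkoxide, held next to the ester arm by the cis-dioxolane, then closes the δ-lactone by acyl substitution with loss of methoxide.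

Step 8
Reactants: 11 (4S,5S,6S)-4,5-(isopropylidenedioxy)-6-methyl-6-vinyltetrahydro-2H-pyran-2-one
Product: 14 (1S,2R,6R)-1,2-(isopropylidenedioxy)-3-methylcyclohex-3-ene-6-carboxylic acid, via trimethylsilyl ketene acetal 12 (not isolated), via trimethylsilyl ester 13 (not isolated)
Conditions: Me3SiCl/Et3N, then LiN(iPr)2, THF, –100 °C; rt, then 60 °C; aq. citric acid
Reagents that add atoms: none
Why: LiN(iPr)2 removes a C6 proton while Me3SiCl is already present, so the lactone enolate is O-silylated before it can expel the C1 oxygen, and the cyclic silyl ketene acetal 12 then undergoes a concerted [3,3] sigmatropic shift in which C5 bonds to C6 as the C3–O bond breaks, giving silyl ester 13 that is hydrolysed on work-up. The closest known reaction is the Ireland–Claisen rearrangement of lactone silyl ketene acetals that bear a vinyl group on the carbinol carbon, which contracts the heterocycle to a cycloalkenecarboxylic acid. The carbocycle closes in the only mode the two-atom C1–C2 tether allows, a boat-like transition state shaped like bicyclo[2.2.2]octane (bridgeheads C3 and C6), and this geometry makes the new C3=C4 ring alkene necessarily cis; the cis-fused ketal already holds C1–C2 eclipsed as that boat requires. The single new stereocentre C6 is fixed by suprafacial chirality transfer from C3: C5 can reach C6 only on the lactone face that carries the vinyl group, and because the C1 oxygen lies on that same face the carboxyl ends trans to it, as in the target. The step needs silylation to outrun β-elimination and the rearrangement to outrun loss of the labile silyl group, which the in situ quench at –100 °C and strictly aprotic warming are meant to secure.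

Step 9
Reactants: 14 (1S,2R,6R)-1,2-(isopropylidenedioxy)-3-methylcyclohex-3-ene-6-carboxylic acid; 15 methyllithium
Product: 16 (1S,2R,6R)-6-acetyl-1,2-(isopropylidenedioxy)-3-methylcyclohex-3-ene
Conditions: 15 (2.2 equiv), Et2O, 0 °C; inverse quench into ice-water
Reagents that add atoms: none
Why: This is the classical conversion of a carboxylic acid into a methyl ketone, in which the second equivalent of methyllithium adds to the lithium carboxylate to give a dilithio gem-diolate that cannot react further and collapses to the ketone only on quenching, and since no enolate is formed C6 keeps its configuration.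

Step 10
Reactants: 16 (1S,2R,6R)-6-acetyl-1,2-(isopropylidenedioxy)-3-methylcyclohex-3-ene
Product: 17 (1S,2R,6R)-1,2-(isopropylidenedioxy)-3-methyl-6-[1-(trifluoromethanesulfonyloxy)vinyl]cyclohex-3-ene
Conditions: KN(SiMe3)2, THF, –78 °C; PhNTf2, –78 to 0 °C
Reagents that add atoms: N-phenylbis(trifluoromethanesulfonimide), O=S(=O)(N(c1ccccc1)S(=O)(=O)C(F)(F)F)C(F)(F)F
Why: Kinetic enolisation by the bulky amide removes a methyl proton rather than the hindered C6–H (whose enolate would expel the C1 oxygen), and O-sulfonylation of the terminal enolate gives the 1,1-disubstituted enol triflate.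

Step 11
Reactants: 17 (1S,2R,6R)-1,2-(isopropylidenedioxy)-3-methyl-6-[1-(trifluoromethanesulfonyloxy)vinyl]cyclohex-3-ene; 18 (tributylstannyl)methanol
Product: 19 (1S,2R,6S)-6-(3-hydroxyprop-1-en-2-yl)-1,2-(isopropylidenedioxy)-3-methylcyclohex-3-ene
Conditions: 18 (1.3 equiv), Pd(PPh3)4 (5 mol %), LiCl, dioxane, 90 °C
Reagents that add atoms: none
Why: Stille coupling of an alkenyl triflate, in which the α-oxygenated hydroxymethyl group is transferred from tin in preference to butyl and chloride assists transmetalation, installs C8 and gives the 2-substituted allylic alcohol directly.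

Step 12
Reactants: 19 (1S,2R,6S)-6-(3-hydroxyprop-1-en-2-yl)-1,2-(isopropylidenedioxy)-3-methylcyclohex-3-ene
Product: 20 (1S,2R,6R)-6-[(2S)-2-(hydroxymethyl)oxiran-2-yl]-1,2-(isopropylidenedioxy)-3-methylcyclohex-3-ene
Conditions: Ti(OiPr)4 (10 mol %), L-(+)-diethyl tartrate (12 mol %), t-BuOOH, 4 Å molecular sieves, CH2Cl2, –20 °C
Reagents that add atoms: tert-butyl hydroperoxide, CC(C)(C)OO
Why: Katsuki–Sharpless epoxidation touches only the alkene that has a free allylic hydroxyl, and L-(+)-tartrate delivers oxygen to the face that gives the 2S glycidol series (the facial sense that turns (E)-alk-2-en-1-ols into 2S,3S epoxy alcohols), so C7 is set under reagent control as 7S, which becomes 7R in the target once C8 outranks C14.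

Step 13
Reactants: 20 (1S,2R,6R)-6-[(2S)-2-(hydroxymethyl)oxiran-2-yl]-1,2-(isopropylidenedioxy)-3-methylcyclohex-3-ene
Product: 21 (1S,2S,3S,4S,6R)-3,4-epoxy-6-[(2S)-2-(hydroxymethyl)oxiran-2-yl]-1,2-(isopropylidenedioxy)-3-methylcyclohexane
Conditions: 3-chloroperoxybenzoic acid, NaHCO3, CH2Cl2, 0 °C
Reagents that add atoms: 3-chloroperoxybenzoic acid, OOC(=O)c1cccc(Cl)c1
Why: Peracid (Prilezhaev) epoxidation of the electron-rich trisubstituted ring alkene should occur anti to the cis-fused ketal, whose allylic C2 oxygen is pseudoaxial on the lower face when the C6 substituent is equatorial, so the oxirane forms cis to C7 and sets C3 and C4.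

Step 14
Reactants: 21 (1S,2S,3S,4S,6R)-3,4-epoxy-6-[(2S)-2-(hydroxymethyl)oxiran-2-yl]-1,2-(isopropylidenedioxy)-3-methylcyclohexane
Product: 22 (1S,2S,3S,4S,6R)-3,4-epoxy-6-[(2R)-2-formyloxiran-2-yl]-1,2-(isopropylidenedioxy)-3-methylcyclohexane
Conditions: Dess–Martin periodinane, NaHCO3, CH2Cl2, 0 °C to rt
Reagents that add atoms: none
Why: Dess–Martin oxidation of the primary epoxy alcohol gives an aldehyde that has no α-hydrogen, so C7 cannot epimerise, and neither oxirane is affected under the buffered conditions.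

Step 15
Reactants: 23 2-methylbut-3-yn-2-ol
Product: 24 (E)-2-methyl-4-(tributylstannyl)but-3-en-2-ol
Conditions: Bu3SnH, PdCl2(PPh3)2 (2 mol %), THF, 0 °C to rt
Reagents that add atoms: tributyltin hydride, CCCC[SnH](CCCC)CCCC
Why: Palladium-catalysed hydrostannation is a syn addition and the bulky tertiary carbinol steers tin to the terminal carbon, giving the (E)-vinylstannane.

Step 16
Reactants: 22 (1S,2S,3S,4S,6R)-3,4-epoxy-6-[(2R)-2-formyloxiran-2-yl]-1,2-(isopropylidenedioxy)-3-methylcyclohexane; 24 (E)-2-methyl-4-(tributylstannyl)but-3-en-2-ol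
Product: 26 (1S,2S,3S,4S,6R)-3,4-epoxy-6-[(2R)-2-[(E)-1,4-dihydroxy-4-methylpent-2-enyl]oxiran-2-yl]-1,2-(isopropylidenedioxy)-3-methylcyclohexane (C8 epimers), via dilithio vinyl reagent 25 (not isolated)
Conditions: 24 (1.3 equiv), n-BuLi (2.1 equiv per 24), THF, –78 to –40 °C; 22, –78 °C; H2O
Reagents that add atoms: none
Why: Deprotonation of the hydroxyl and tin–lithium exchange give the (E)-vinyllithium with retention of alkene geometry, which adds to the non-enolisable aldehyde at –78 °C, where oxiranes are inert, and the C8 epimers are not separated because C8 becomes a carbonyl.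

Step 17
Reactants: 26 (1S,2S,3S,4S,6R)-3,4-epoxy-6-[(2R)-2-[(E)-1,4-dihydroxy-4-methylpent-2-enyl]oxiran-2-yl]-1,2-(isopropylidenedioxy)-3-methylcyclohexane
Product: 27 (1S,2S,3S,4S,6R)-3,4-epoxy-6-[(2R)-2-[(E)-4-hydroxy-4-methylpent-2-enoyl]oxiran-2-yl]-1,2-(isopropylidenedioxy)-3-methylcyclohexane
Conditions: Dess–Martin periodinane, NaHCO3, CH2Cl2, 0 °C
Reagents that add atoms: none
Why: Dess–Martin oxidation turns the secondary allylic alcohol into the (E)-enone and cannot oxidise the tertiary C11 hydroxyl.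

Step 18
Reactants: 27 (1S,2S,3S,4S,6R)-3,4-epoxy-6-[(2R)-2-[(E)-4-hydroxy-4-methylpent-2-enoyl]oxiran-2-yl]-1,2-(isopropylidenedioxy)-3-methylcyclohexane
Product: 28 (1S,2S,3R,4S,6R)-3,4-epoxy-6-[(2R)-2-[(E)-4-hydroxy-4-methylpent-2-enoyl]oxiran-2-yl]-3-methylcyclohexane-1,2-diol
Conditions: AcOH/H2O (4:1), 35 °C
Reagents that add atoms: none
Why: A weak aqueous acid hydrolyses the cis-fused ketal while both oxiranes are deactivated towards acid opening (the ring one by the oxygen on C2, the side-chain one by the C8 carbonyl) and the electron-poor enone keeps the tertiary hydroxyl from ionising, as in the unmasking of epoxy cyclitol ketals.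

Step 19
Reactants: 28 (1S,2S,3R,4S,6R)-3,4-epoxy-6-[(2R)-2-[(E)-4-hydroxy-4-methylpent-2-enoyl]oxiran-2-yl]-3-methylcyclohexane-1,2-diol; 29 3-methylbutanoyl chloride
Product: 30 (1S,2S,3R,4S,6R)-3,4-epoxy-2-hydroxy-6-[(2R)-2-[(E)-4-hydroxy-4-methylpent-2-enoyl]oxiran-2-yl]-3-methylcyclohexyl 3-methylbutanoate
Conditions: 29 (1.1 equiv), 2,4,6-collidine, CH2Cl2, –40 to 0 °C
Reagents that add atoms: none
Why: Kinetic acylation with an acid chloride and a hindered pyridine base should take the equatorial C1 hydroxyl, whose neighbour C6 is a CH, rather than the axial C2 hydroxyl flanked by the fully substituted C3 or the tertiary C11 hydroxyl.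

Step 20
Reactants: 30 (1S,2S,3R,4S,6R)-3,4-epoxy-2-hydroxy-6-[(2R)-2-[(E)-4-hydroxy-4-methylpent-2-enoyl]oxiran-2-yl]-3-methylcyclohexyl 3-methylbutanoate
Product: 31 (1S,3S,4S,6R)-3,4-epoxy-6-[(2R)-2-[(E)-4-hydroxy-4-methylpent-2-enoyl]oxiran-2-yl]-3-methyl-2-oxocyclohexyl 3-methylbutanoate (CNP0292003.1)
Conditions: Dess–Martin periodinane, NaHCO3, CH2Cl2, 0 °C to rt
Reagents that add atoms: none
Why: Buffered Dess–Martin oxidation of the remaining secondary C2 hydroxyl gives the ketone without base, so the now acidic C1–H is not epimerised and the ester does not migrate.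

Compound list
1 | 2-deoxy-D-ribose (2-deoxy-D-erythro-pentose) | O=CC[C@H](O)[C@H](O)CO | starting material
2 | 2-deoxy-3,4-O-isopropylidene-D-erythro-pentopyranose (anomer mixture) | OC1C[C@@H]2OC(C)(C)O[C@@H]2CO1 | intermediate
3 | (4S,5R)-4,5-(isopropylidenedioxy)tetrahydro-2H-pyran-2-one (2-deoxy-3,4-O-isopropylidene-D-erythro-pentono-1,5-lactone) | O=C1C[C@@H]2OC(C)(C)O[C@@H]2CO1 | intermediate
4 | methyl 2-[(4S,5R)-5-(hydroxymethyl)-2,2-dimethyl-1,3-dioxolan-4-yl]acetate | COC(=O)C[C@@H]1OC(C)(C)O[C@@H]1CO | intermediate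
5 | methyl 2-[(4S,5S)-5-formyl-2,2-dimethyl-1,3-dioxolan-4-yl]acetate | COC(=O)C[C@@H]1OC(C)(C)O[C@@H]1C=O | intermediate
6 | methylmagnesium bromide | C[Mg]Br | starting material
7 | methyl 2-[(4S,5R)-5-(1-hydroxyethyl)-2,2-dimethyl-1,3-dioxolan-4-yl]acetate (carbinol epimers) | COC(=O)C[C@@H]1OC(C)(C)O[C@@H]1C(C)O | intermediate
8 | methyl 2-[(4S,5S)-5-acetyl-2,2-dimethyl-1,3-dioxolan-4-yl]acetate | COC(=O)C[C@@H]1OC(C)(C)O[C@@H]1C(C)=O | intermediate
9 | vinylmagnesium bromide | C=C[Mg]Br | starting material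
10 | bromomagnesium alkoxide of methyl 2-[(4S,5S)-5-[(2S)-2-hydroxybut-3-en-2-yl]-2,2-dimethyl-1,3-dioxolan-4-yl]acetate | COC(=O)C[C@@H]1OC(C)(C)O[C@@H]1[C@](C)(C=C)O[Mg]Br | intermediate
11 | (4S,5S,6S)-4,5-(isopropylidenedioxy)-6-methyl-6-vinyltetrahydro-2H-pyran-2-one (vinyl cis to the ketal oxygens; lactone C2/C3/C4/C5/C6 = C7/C6/C1/C2/C3, vinyl = C4=C5) | O=C1C[C@@H]2OC(C)(C)O[C@@H]2[C@](C)(C=C)O1 | intermediate
12 | trimethylsilyl ketene acetal of 11 (C6=C7 double bond, OSiMe3 on C7) | C[Si](C)(C)OC1=C[C@@H]2OC(C)(C)O[C@@H]2[C@](C)(C=C)O1 | intermediate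
13 | trimethylsilyl (1S,2R,6R)-1,2-(isopropylidenedioxy)-3-methylcyclohex-3-ene-6-carboxylate | CC2(C)O[C@@H]1[C@H](O2)C(C)=CC[C@H]1C(=O)O[Si](C)(C)C | intermediate
14 | (1S,2R,6R)-1,2-(isopropylidenedioxy)-3-methylcyclohex-3-ene-6-carboxylic acid (carboxyl trans to the C1 oxygen) | CC2(C)O[C@@H]1[C@H](O2)C(C)=CC[C@H]1C(=O)O | intermediate
15 | methyllithium | [Li]C | starting material
16 | (1S,2R,6R)-6-acetyl-1,2-(isopropylidenedioxy)-3-methylcyclohex-3-ene | CC2(C)O[C@@H]1[C@H](O2)C(C)=CC[C@H]1C(C)=O | intermediate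
17 | (1S,2R,6R)-1,2-(isopropylidenedioxy)-3-methyl-6-[1-(trifluoromethanesulfonyloxy)vinyl]cyclohex-3-ene | CC2(C)O[C@@H]1[C@H](O2)C(C)=CC[C@H]1C(=C)OS(=O)(=O)C(F)(F)F | intermediate
18 | (tributylstannyl)methanol | OC[Sn](CCCC)(CCCC)CCCC | starting material
19 | (1S,2R,6S)-6-(3-hydroxyprop-1-en-2-yl)-1,2-(isopropylidenedioxy)-3-methylcyclohex-3-ene | CC2(C)O[C@@H]1[C@H](O2)C(C)=CC[C@H]1C(=C)CO | intermediate
20 | (1S,2R,6R)-6-[(2S)-2-(hydroxymethyl)oxiran-2-yl]-1,2-(isopropylidenedioxy)-3-methylcyclohex-3-ene | CC2(C)O[C@@H]1[C@H](O2)C(C)=CC[C@H]1[C@]3(CO)CO3 | intermediate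
21 | (1S,2S,3S,4S,6R)-3,4-epoxy-6-[(2S)-2-(hydroxymethyl)oxiran-2-yl]-1,2-(isopropylidenedioxy)-3-methylcyclohexane (ring oxirane trans to the ketal, cis to C7) | CC2(C)O[C@@H]1[C@H](O2)[C@@]3(C)O[C@H]3C[C@H]1[C@]4(CO)CO4 | intermediate
22 | (1S,2S,3S,4S,6R)-3,4-epoxy-6-[(2R)-2-formyloxiran-2-yl]-1,2-(isopropylidenedioxy)-3-methylcyclohexane | CC2(C)O[C@@H]1[C@H](O2)[C@@]3(C)O[C@H]3C[C@H]1[C@]4(C=O)CO4 | intermediate
23 | 2-methylbut-3-yn-2-ol | C#CC(C)(C)O | starting material
24 | (E)-2-methyl-4-(tributylstannyl)but-3-en-2-ol | CCCC[Sn](CCCC)(CCCC)/C=C/C(C)(C)O | intermediate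
25 | lithium (E)-4-lithio-2-methylbut-3-en-2-olate | [Li]/C=C/C(C)(C)O[Li] | intermediate
26 | (1S,2S,3S,4S,6R)-3,4-epoxy-6-[(2R)-2-[(E)-1,4-dihydroxy-4-methylpent-2-enyl]oxiran-2-yl]-1,2-(isopropylidenedioxy)-3-methylcyclohexane (C8 epimers) | CC2(C)O[C@@H]1[C@H](O2)[C@@]3(C)O[C@H]3C[C@H]1[C@]4(C(O)/C=C/C(C)(C)O)CO4 | intermediate
27 | (1S,2S,3S,4S,6R)-3,4-epoxy-6-[(2R)-2-[(E)-4-hydroxy-4-methylpent-2-enoyl]oxiran-2-yl]-1,2-(isopropylidenedioxy)-3-methylcyclohexane | CC2(C)O[C@@H]1[C@H](O2)[C@@]3(C)O[C@H]3C[C@H]1[C@]4(C(=O)/C=C/C(C)(C)O)CO4 | intermediate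
28 | (1S,2S,3R,4S,6R)-3,4-epoxy-6-[(2R)-2-[(E)-4-hydroxy-4-methylpent-2-enoyl]oxiran-2-yl]-3-methylcyclohexane-1,2-diol | O[C@@H]1[C@H](O)[C@@]2(C)O[C@H]2C[C@H]1[C@]3(C(=O)/C=C/C(C)(C)O)CO3 | intermediate
29 | 3-methylbutanoyl chloride (isovaleryl chloride) | CC(C)CC(Cl)=O | starting material
30 | (1S,2S,3R,4S,6R)-3,4-epoxy-2-hydroxy-6-[(2R)-2-[(E)-4-hydroxy-4-methylpent-2-enoyl]oxiran-2-yl]-3-methylcyclohexyl 3-methylbutanoate (ester on O1, free hydroxyl on C2) | CC(C)CC(=O)O[C@@H]1[C@H](O)[C@@]2(C)O[C@H]2C[C@H]1[C@]3(C(=O)/C=C/C(C)(C)O)CO3 | intermediate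
31 | (1S,3S,4S,6R)-3,4-epoxy-6-[(2R)-2-[(E)-4-hydroxy-4-methylpent-2-enoyl]oxiran-2-yl]-3-methyl-2-oxocyclohexyl 3-methylbutanoate (CNP0292003.1) | CC(C)CC(=O)O[C@@H]1C(=O)[C@@]2(C)O[C@H]2C[C@H]1[C@]1(C(=O)/C=C/C(C)(C)O)CO1 | target

Total step count: 20 (steps 1–20; step 15 prepares the side-chain stannane).
Longest linear sequence: 19 steps (1 to 31 through steps 1–14 and 16–20).

Steps most likely to fail

Step 8. What may go wrong: β-elimination of the C1 ketal oxygen from the lithium enolate before it is silylated, or loss of the labile trimethylsilyl group from the ketene acetal before the boat is reached. The fallback sets out from 11 and comes back at 14. It changes the order of events at the carbonyl so that no metal enolate is ever formed. Et3N and tert-butyldimethylsilyl triflate (CH2Cl2, 0 °C) silylate the lactone carbonyl first and the amine then removes the C6 proton. This gives the isolable tert-butyldimethylsilyl ketene acetal F1, which is purified and heated on its own in toluene at 100 °C to give, through the same boat, the tert-butyldimethylsilyl ester F2. K2CO3 in aqueous methanol followed by mild acidification cleaves the silyl ester to 14.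

Step 18. What may go wrong: acid-promoted opening of the C3–C4 oxirane (or of the side-chain oxirane) competing with hydrolysis of the ketal. The fallback sets out from 17 and comes back at 28. It exchanges the ketal for fluoride-labile ethers before any oxirane exists. Aqueous trifluoroacetic acid in THF removes the ketal from the acid-stable enol triflate to give diol triflate F3, and triethylsilyl triflate with 2,6-lutidine gives the bis(triethylsilyl) ether F4. The chemistry of steps 11–17 is then repeated on the silyl series: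
- Stille hydroxymethylation gives allylic alcohol F5.
- Sharpless epoxidation with L-(+)-tartrate gives epoxy alcohol F6.
- Peracid epoxidation anti to the bulky allylic silyl ether gives bis-epoxide F7.
- Dess–Martin oxidation gives aldehyde F8.
- Addition of 25 gives diol F9.
- Dess–Martin oxidation gives enone F10.

HF·pyridine buffered with pyridine in THF at 0 °C then removes both silyl ethers under conditions that oxiranes tolerate and gives 28.

Step 19. What may go wrong: acylation at the wrong hydroxyl, acyl migration between O1 and O2, or double acylation. The fallback sets out from 28 and comes back at 30. It replaces substrate-controlled kinetic acylation by tin-acetal activation. Bu2SnO in methanol at 60 °C converts the cis-1,2-diol into the dibutylstannylene acetal F11, in which the equatorial C1 oxygen is the activated one. After evaporation, 29 in CH2Cl2 at 0 °C should acylate that oxygen only and give 30.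

Further compounds
F1 | step 8 | tert-butyldimethylsilyl ketene acetal of 11 (C6=C7 double bond, silyloxy group on C7) | CC(C)(C)[Si](C)(C)OC1=C[C@@H]2OC(C)(C)O[C@@H]2[C@](C)(C=C)O1
F2 | step 8 | tert-butyldimethylsilyl (1S,2R,6R)-1,2-(isopropylidenedioxy)-3-methylcyclohex-3-ene-6-carboxylate | CC2(C)O[C@@H]1[C@H](O2)C(C)=CC[C@H]1C(=O)O[Si](C)(C)C(C)(C)C
F3 | step 18 | (1S,2R,6R)-3-methyl-6-[1-(trifluoromethanesulfonyloxy)vinyl]cyclohex-3-ene-1,2-diol | O[C@@H]1[C@H](O)C(C)=CC[C@H]1C(=C)OS(=O)(=O)C(F)(F)F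
F4 | step 18 | (1S,2R,6R)-3-methyl-1,2-bis(triethylsilyloxy)-6-[1-(trifluoromethanesulfonyloxy)vinyl]cyclohex-3-ene | CC[Si](CC)(CC)O[C@@H]1[C@H](O[Si](CC)(CC)CC)C(C)=CC[C@H]1C(=C)OS(=O)(=O)C(F)(F)F
F5 | step 18 | (1S,2R,6S)-6-(3-hydroxyprop-1-en-2-yl)-3-methyl-1,2-bis(triethylsilyloxy)cyclohex-3-ene | CC[Si](CC)(CC)O[C@@H]1[C@H](O[Si](CC)(CC)CC)C(C)=CC[C@H]1C(=C)CO
F6 | step 18 | (1S,2R,6R)-6-[(2S)-2-(hydroxymethyl)oxiran-2-yl]-3-methyl-1,2-bis(triethylsilyloxy)cyclohex-3-ene | CC[Si](CC)(CC)O[C@@H]1[C@H](O[Si](CC)(CC)CC)C(C)=CC[C@H]1[C@]2(CO)CO2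
F7 | step 18 | (1S,2S,3S,4S,6R)-3,4-epoxy-6-[(2S)-2-(hydroxymethyl)oxiran-2-yl]-3-methyl-1,2-bis(triethylsilyloxy)cyclohexane | CC[Si](CC)(CC)O[C@@H]1[C@H](O[Si](CC)(CC)CC)[C@@]2(C)O[C@H]2C[C@H]1[C@]3(CO)CO3
F8 | step 18 | (1S,2S,3S,4S,6R)-3,4-epoxy-6-[(2R)-2-formyloxiran-2-yl]-3-methyl-1,2-bis(triethylsilyloxy)cyclohexane | CC[Si](CC)(CC)O[C@@H]1[C@H](O[Si](CC)(CC)CC)[C@@]2(C)O[C@H]2C[C@H]1[C@]3(C=O)CO3
F9 | step 18 | (1S,2S,3S,4S,6R)-3,4-epoxy-6-[(2R)-2-[(E)-1,4-dihydroxy-4-methylpent-2-enyl]oxiran-2-yl]-3-methyl-1,2-bis(triethylsilyloxy)cyclohexane (C8 epimers) | CC[Si](CC)(CC)O[C@@H]1[C@H](O[Si](CC)(CC)CC)[C@@]2(C)O[C@H]2C[C@H]1[C@]3(C(O)/C=C/C(C)(C)O)CO3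
F10 | step 18 | (1S,2S,3S,4S,6R)-3,4-epoxy-6-[(2R)-2-[(E)-4-hydroxy-4-methylpent-2-enoyl]oxiran-2-yl]-3-methyl-1,2-bis(triethylsilyloxy)cyclohexane | CC[Si](CC)(CC)O[C@@H]1[C@H](O[Si](CC)(CC)CC)[C@@]2(C)O[C@H]2C[C@H]1[C@]3(C(=O)/C=C/C(C)(C)O)CO3
F11 | step 19 | 1,2-O-dibutylstannylene acetal of 28 | CCCC[Sn]1(CCCC)O[C@@H]2[C@H](O1)[C@@]3(C)O[C@H]3C[C@H]2[C@]4(C(=O)/C=C/C(C)(C)O)CO4
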